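## Analysis of the target

The target is a trans-fused decalin (ring A: C1–C5 and C10; ring B: C5–C10; labdane numbering) whose C9 carries a two-carbon tether (C11–C12) to C13 of a furan-2(5H)-one (C13=C14, C15 the OCH2, C16 the carbonyl). C4 bears two hydroxymethyl groups (C18, C19) and is not a stereocentre; C8 bears a third (C17). The four stereocentres C5, C10, C9 and C8 are contiguous and have the configuration 5S,8S,9R,10S. The C20 methyl on C10 is axial, H5 and H9 lie on the opposite face (trans ring fusion, C11 equatorial), and C17 is equatorial, so C11 and C17 are trans-diequatorial. The butenolide is sensitive to base, hydride, nucleophiles and hydrogenation, so it has to be finished late, and the three primary hydroxyls plus the oxygenated precursor of C11 must be told apart. The hard points are the quaternary C10 flanked by two stereocentres, the one-carbon oxygenated branches on C4 and C8, and the C8 configuration, which is opposite to what addition from the open face of a C7=C8 alkene would give. The strategy rests on one structural observation: in ring B, C8 (with C17) is 1,4 to C5 (with C4), the substitution pattern of a p-menthane. Ring B with C17 and the three-carbon unit C4/C3/C18 is therefore the complete skeleton of carvone, and ring A needs only the two substituents on C10 (C20 and C1–C2) and a single new bond, C2–C3. The target belongs to the ent-series, which calls for (S)-carvone, whose stereocentre becomes C5.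

## Retrosynthetic reasoning

37 from 36. The last step only removes the acetonide on O18/O19 and the silyl ether on O17. All carbon–carbon bonds and all four stereocentres are in place, and the butenolide tolerates dilute acid, so nothing can be scrambled at the end.

36 from 33, and 33 from 31 plus 32. The C13=C14 bond is introduced by selenoxide elimination from the saturated lactone 33. Compound 33 is cut at C11–C12, a bond between two sp3 carbons away from every stereocentre, so the coupling has no stereochemical task and all five carbons C12–C16 arrive in one bought piece, 32. A radical conjugate addition is chosen because C11 is a beta-branched primary carbon next to the quaternary C10, where SN2 chemistry is slow, and because the radical must be generated only after ring B is saturated (a C11 radical next to a C7=C8 alkene could rearrange).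

31 back to 28. The iodide 31 comes from alcohol 30. A pivalate on O11 (29, 28) and a silyl ether on O17 separate in time two primary alcohols that could not be differentiated by reactivity.

28 from 25, and 25 from 23. C8 is the one stereocentre that steric approach control would set wrongly, so it is traced back to an aldehyde (27) that can be equilibrated: the formyl group goes equatorial, trans to the C11 arm and away from the axial C20. The aldehyde comes from the enal 25, and 25 from allylic oxidation of the carvone methyl group in 23. This is why the C7=C8 alkene of carvone is kept until this point.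

23 and 22 from 20. The C9–H bond is cut, leading to the exocyclic C9=C11 diene 20. Hydroboration delivers hydrogen to C9 on the face away from the axial C20 on the neighbouring carbon, which is the configuration required, and places oxygen on C11.

20 from 19, and 13 from 12. C11 is attached to the C9 ketone of 12 as a silylmethyl nucleophile, and the alkene is released later by Peterson elimination. Keeping C11 latent as the tertiary carbinol 13 removes the ketone before borane and hydroxide are used on ring A and prevents a second exocyclic alkene from competing with C4=C18.

19 and 18 from 13. The C4–C19 bond is cut by a retro-aldol with a one-carbon aldehyde (16 to 17 to 18, aldol then crossed Cannizzaro). The aldehyde 16 comes from hydroboration and oxidation of the C4=C18 methylidene group (15), the handle left by the ring-forming step.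

12 from 10. The C2 hydroxyl in 10 has no counterpart in the target and is removed by radical deoxygenation through 11.

10 from 9. This is the key disconnection, C2–C3: an intramolecular carbonyl-ene reaction between the aldehyde of 9 and its isopropenyl group. It is made here because it is the only bond missing between a carvone that already carries every carbon of ring A and the decalin, and because the ene reaction leaves C4=C18 ready for the C4 chemistry.

9 back to 1. The aldehyde arm is traced through diol 8 to ester 7, and the quaternary C10 to two enolate alkylations of 1, first with 2 (via 4), then with 5. The second electrophile enters opposite to the isopropenyl group, which places C1 trans to C4 as the trans-decalin requires.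

## Alternatives that were turned down

Alternative 1: Both C5–C10 and C8–C9 are cut, which opens rings A and B at once to an open-chain substrate. In the forward direction a chiral oxazaborolidinium Lewis acid would bind the C11 formyl group of an (E)-C9=C10 enal while an (E,E)-diene C5=C6–C7=C8 at the other end of the C1–C4 tether adds to it, giving the octalin aldehyde A1.
- In its favour: two rings, two carbon–carbon bonds and the relative configuration of C5, C9 and C10 in one step, absolute configuration from a catalyst, and C11 already an aldehyde. On bonds formed per step it is clearly stronger than the chosen route.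
- Against it: the C5–C10 bond would join a diene terminus next to the fully substituted C4 and a beta,beta-disubstituted enal carbon that becomes quaternary. This is a congested and electronically poor pairing for this type of Lewis acid activation, and a thermal background reaction would erode the selectivity.
- A1 also has C17 axial, the wrong C8 configuration. Because C17 is an ether there, correcting it costs deprotection, oxidation, epimerisation and reduction on top of saturating C6=C7.
- The benzyl ethers must later be removed without reducing the butenolide, and the substrate needs its own multi-step synthesis with three defined alkene geometries.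
- The chosen strategy instead takes C5 from (S)-carvone with no catalyst-controlled step and forms only one unhindered bond in its ring closure.

Alternative 2: C9–C10 is cut with C11 at the acid level. The precursor is a six-membered lactone (C11 carbonyl, ring oxygen on C6) whose C6 carries the ring A cyclohexene through C5=C10. Its silyl ketene acetal would undergo an Ireland–Claisen shift that bonds C9 to C10, breaks C6–O and turns the lactone into carbocyclic ring B, giving the acid A2.
- In its favour: the quaternary C10 is made by a suprafacial sigmatropic shift with transfer of chirality from C6, which is as dependable as, or more so than, the diastereoselective alkylation of the chosen route, and C17 is already equatorial.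
- Against it: the ring-constrained transition state gives A2 with the C9 acid axial, so C9 must be epimerised next to a quaternary carbon.
- C5 is still sp2 in A2 and must be set by hydrogenating a trisubstituted alkene wedged between C4 and C10. C11 arrives one oxidation level too high.
- The lactone needs two stereocentres (C6 and C8) built enantioselectively before the key step.
- The chosen route has C5 and C10 fixed before any ring is formed and sets C9 directly by hydroboration.

Alternative 3: Ring B is opened at C8–C9 to a ring A cyclohexane with a vinyl group (C9=C11) on C10 and a but-3-enyl chain ending in C8=C17 on C5. A zirconocene equivalent generated in situ would couple the two alkenes to a zirconacyclopentane, and oxygen would convert both carbon–zirconium bonds into hydroxyls, giving the diol A3.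
- In its favour: C8 and C9 are set together, trans-diequatorial, and C11 and C17 arrive oxygenated at the right level. The chosen route spends about ten steps on the same ground, so on step economy for ring B this alternative is stronger.
- Against it: one alkene sits on a quaternary carbon and the new ring is six-membered, the slower and less selective class of such couplings, and oxygenation of zirconacycles is only moderately efficient.
- A3 shows two very similar primary hydroxyls that must be distinguished before the side chain is built, whereas in the chosen route they appear at different times.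
- Its precursor, with a vicinal quaternary/tertiary pair at C10/C5, has no obvious chiral-pool origin.
- The chosen strategy offers C5 and C10 from carvone in two alkylations with every carvone carbon used, and it concentrates risk in one ene reaction with close precedent.

Key step: step 5

Remarks on the chemistry: labdane numbering is used for all bicyclic compounds. From 10 onwards every compound is a trans-decalin with H5 anti to the C20 methyl. Stereocentres that form as mixtures and are erased later (C6 of 4, the carbinol carbon of 8, C9 in 13–19, C4 in 14–17, C8 in 26, C13 in 33–35) are left undefined in the SMILES.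

## Route

Step 1
Reactants: 1 (S)-(+)-carvone; 2 iodomethane
Product: 4 (5S)-2,6-dimethyl-5-(prop-1-en-2-yl)cyclohex-2-en-1-one (6-methylcarvone; C6 epimers), via lithium dienolate 3 (not isolated)
Conditions: LiN(i-Pr)2, THF, −78 °C; MeI, −78 to 0 °C
Reagents that add atoms: none
Why: Kinetic deprotonation of the enone at the alpha-prime carbon (the future C10) and SN2 methylation (enolate alkylation); both C6 epimers give the same enolate in step 2, so this centre needs no control.

Step 2
Reactants: 4 (5S)-2,6-dimethyl-5-(prop-1-en-2-yl)cyclohex-2-en-1-one; 5 methyl bromoacetate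
Product: 7 methyl 2-[(1R,6R)-1,3-dimethyl-2-oxo-6-(prop-1-en-2-yl)cyclohex-3-en-1-yl]acetate, via lithium enolate 6 (not isolated)
Conditions: LiN(i-Pr)2, THF, −78 to −20 °C; BrCH2CO2Me, DMPU, −78 to 0 °C
Reagents that add atoms: none
Why: Alkylation of the tetrasubstituted enolate; the electrophile approaches the face opposite the neighbouring isopropenyl group, which sets quaternary C10 with the acetate arm (C1–C2) trans to the isopropenyl group (C4) and the methyl (C20) cis to it.

Step 3
Reactants: 7 methyl 2-[(1R,6R)-1,3-dimethyl-2-oxo-6-(prop-1-en-2-yl)cyclohex-3-en-1-yl]acetate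
Product: 8 2-[(1R,6R)-2-hydroxy-1,3-dimethyl-6-(prop-1-en-2-yl)cyclohex-3-en-1-yl]ethan-1-ol (carbinol epimers)
Conditions: LiAlH4, Et2O, 0 °C
Reagents that add atoms: none
Why: Hydride reduction of the ester to the primary alcohol and 1,2-reduction of the hindered enone to the allylic alcohol; the carbinol epimers converge in step 4.

Step 4
Reactants: 8 2-[(1R,6R)-2-hydroxy-1,3-dimethyl-6-(prop-1-en-2-yl)cyclohex-3-en-1-yl]ethan-1-ol
Product: 9 2-[(1R,6R)-1,3-dimethyl-2-oxo-6-(prop-1-en-2-yl)cyclohex-3-en-1-yl]acetaldehyde
Conditions: (COCl)2, DMSO, CH2Cl2, −78 °C; Et3N, −78 to 0 °C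
Reagents that add atoms: none
Why: Swern oxidation; both hydroxyls are turned into alkoxysulfonium ions before base is added, so the hydroxy aldehyde cannot close to a lactol and be over-oxidised to a lactone, and C10 is quaternary so nothing can epimerise.

Step 5
Reactants: 9 2-[(1R,6R)-1,3-dimethyl-2-oxo-6-(prop-1-en-2-yl)cyclohex-3-en-1-yl]acetaldehyde
Product: 10 (4aR,7S,8aR)-7-hydroxy-2,8a-dimethyl-5-methylidene-4a,5,6,7,8,8a-hexahydronaphthalen-1(4H)-one (C2 hydroxyl axial and syn to C20)
Conditions: Me2AlCl (2 equiv), CH2Cl2, −78 to 0 °C; cold dilute HCl work-up
Reagents that add atoms: none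
Why: Me2AlCl binds the aldehyde oxygen (the hindered, conjugated C9 ketone is the weaker donor and the excess covers it), the terminal alkene carbon C3 attacks C2, and a C18 hydrogen passes to oxygen through a six-centre array, ending on an Al–CH3 group as methane; this is a type 2 intramolecular carbonyl-ene reaction, and the closest known case is the Me2AlCl-promoted cyclisation of 5-methylhex-5-enals to 3-methylidenecyclohexanols. Ring A closes as a six-membered ring, exo with respect to the C=O bond and endo with respect to the C3=C4 bond, since both alkene carbons end up in the ring. The ring fusion is not decided in this step: the C1 arm on C10 and C4 on C5 are trans and can only reach each other from equatorial positions, so the cis-decalin is not accessible. The one new stereocentre, C2, is set by the chair-like transition state, because hydrogen transfer is possible only when the oxygen lies over the C4–C18 unit, that is axial and syn to C20; the equatorial epimer would point to a stepwise cationic path, and either epimer is deoxygenated to the same 12. The step needs chemoselectivity (aldehyde over ketone, secured by sterics and conjugation), loss of the C18 hydrogen and not a C3 or C5 hydrogen (secured by the cyclic hydrogen transfer, the low temperature and a Lewis acid that consumes the proton), and no epimerisation (C10 is quaternary, C5 is not acidic).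

Step 6
Reactants: 10 (4aR,7S,8aR)-7-hydroxy-2,8a-dimethyl-5-methylidene-4a,5,6,7,8,8a-hexahydronaphthalen-1(4H)-one
Product: 11 O-[(2S,4aR,8aR)-7,8a-dimethyl-4-methylidene-8-oxo-1,2,3,4,4a,5,8,8a-octahydronaphthalen-2-yl] O-phenyl carbonothioate
Conditions: PhOC(S)Cl, pyridine, DMAP, CH2Cl2, 0 °C to rt
Reagents that add atoms: O-phenyl chlorothionoformate, S=C(Cl)Oc1ccccc1
Why: Acylation of the secondary alcohol to the aryl thionocarbonate (activation for a Barton–McCombie deoxygenation); no strong base is used, so the enone and its gamma-hydrogens are left alone.

Step 7
Reactants: 11 O-phenyl thionocarbonate of 10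
Product: 12 (4aR,8aR)-2,8a-dimethyl-5-methylidene-4a,5,6,7,8,8a-hexahydronaphthalen-1(4H)-one
Conditions: Bu3SnH, AIBN (cat.), toluene, 90 °C
Reagents that add atoms: none
Why: Barton–McCombie radical deoxygenation; at a normal Bu3SnH concentration the secondary C2 radical is reduced before the reversible three-membered closure onto C4=C18 can lead anywhere, and the C2 stereocentre disappears.

Step 8
Reactants: 12 (4aR,8aR)-2,8a-dimethyl-5-methylidene-4a,5,6,7,8,8a-hexahydronaphthalen-1(4H)-one
Product: 13 (4aR,8aR)-2,8a-dimethyl-5-methylidene-1-[(trimethylsilyl)methyl]-1,4,4a,5,6,7,8,8a-octahydronaphthalen-1-ol (C9 carbinol; either epimer serves)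
Conditions: Me3SiCH2Li, THF/pentane, −78 to 0 °C; aq. NH4Cl
Reagents that add atoms: (trimethylsilyl)methyllithium, [Li]C[Si](C)(C)C
Why: 1,2-Addition of the organolithium to the C9 ketone, which has no alpha-hydrogen (first half of a Peterson olefination); the tertiary carbinol brings in C11 and takes the ketone out of play for the borane and hydroxide steps that follow.

Step 9
Reactants: 13 C9 carbinol with the (trimethylsilyl)methyl group
Product: 15 the C18 primary alcohol (13 with C4=C18 converted into C4H–C18H2OH; C4 epimers), via C18 organoborane 14 (not isolated)
Conditions: 9-BBN, THF, rt to 45 °C; then NaOH, H2O2, 0 °C to rt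
Reagents that add atoms: hydrogen peroxide, OO
Why: Hydroboration–oxidation; 9-BBN selects the 1,1-disubstituted C4=C18 over the trisubstituted C7=C8 and puts boron on the terminal C18, and the C4 configuration does not matter because C4 becomes symmetric in step 11.

Step 10
Reactants: 15 the C18 primary alcohol
Product: 16 the C18 aldehyde (C4H–CHO, C9 carbinol unchanged)
Conditions: Dess–Martin periodinane, NaHCO3, CH2Cl2, 0 °C to rt
Reagents that add atoms: none
Why: Dess–Martin oxidation of the primary alcohol under buffered conditions; the tertiary carbinol cannot be oxidised.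

Step 11
Reactants: 16 the C18 aldehyde
Product: 18 the 4,4-bis(hydroxymethyl) triol (C18 and C19 hydroxyls, C9 carbinol), via aldol adduct 17 (not isolated)
Conditions: aq. CH2O (excess), KOH, EtOH/H2O, rt to 50 °C
Reagents that add atoms: formaldehyde, C=O
Why: Aldol addition of the alpha-branched aldehyde to formaldehyde creates the quaternary C4, and the adduct, which can no longer enolise, is reduced by a second formaldehyde in a crossed Cannizzaro reaction; C4 then carries two identical arms and is not a stereocentre.

Step 12
Reactants: 18 the 4,4-bis(hydroxymethyl) triol
Product: 19 the O18,O19-acetonide of 18 (spiro 2,2-dimethyl-1,3-dioxane at C4)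
Conditions: Me2C(OMe)2, PPTS (cat.), CH2Cl2, rt
Reagents that add atoms: 2,2-dimethoxypropane, COC(C)(C)OC
Why: Acid-catalysed acetal exchange gives the six-membered acetonide of the 1,3-diol; any beta-hydroxysilane that eliminates under the mild acid only arrives early at 20.

Step 13
Reactants: 19 the acetonide carbinol
Product: 20 the (5S,10R) diene acetonide with exocyclic C9=C11 and C7=C8 (C17 methyl on C8)
Conditions: KH, THF, 0 °C to rt
Reagents that add atoms: none
Why: Base-induced Peterson elimination (syn loss of the silanolate from the potassium alkoxide); silicon dictates that the double bond forms only toward C11, so no positional isomer of the diene can arise and no cation is involved.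

Step 14
Reactants: 20 the diene acetonide
Product: 22 the (5S,9R,10R) C11 alcohol (H9 anti to C20, C7=C8 retained), via C11 organoborane 21 (not isolated)
Conditions: 9-BBN, THF, rt to 60 °C; then NaOH, H2O2, 0 °C to rt
Reagents that add atoms: hydrogen peroxide, OO
Why: Hydroboration–oxidation of the exocyclic terminus of the diene: boron goes to C11 and hydrogen is delivered to C9 on the face opposite the axial C20 methyl on the adjacent C10, which sets C9 with H9 anti to C20 and the C11 arm equatorial; the trisubstituted C7=C8 does not react with 9-BBN.

Step 15
Reactants: 22 the C11 alcohol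
Product: 23 the C11 pivalate
Conditions: t-BuCOCl, pyridine, DMAP (cat.), CH2Cl2, 0 °C to rt
Reagents that add atoms: pivaloyl chloride, CC(C)(C)C(=O)Cl
Why: Acylation of the primary alcohol; the pivalate is chosen because it resists the base of step 18 and does not migrate to O17.

Step 16
Reactants: 23 the C11 pivalate
Product: 25 the C17 enal (C7=C8–CHO), via allylic alcohol 24 (not isolated)
Conditions: SeO2 (cat.), t-BuOOH, CH2Cl2, rt; then Dess–Martin periodinane, NaHCO3, CH2Cl2, rt
Reagents that add atoms: selenium dioxide, O=[Se]=O; tert-butyl hydroperoxide, CC(C)(C)OO
Why: Allylic oxidation by SeO2 (ene reaction, then [2,3]-sigmatropic shift) at the methyl group on the more substituted alkene carbon C8, the methyl being preferred over the hindered methine C9–H; the second oxidant brings the allylic alcohol and any enal already formed to the single enal 25.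

Step 17
Reactants: 25 the C17 enal
Product: 26 the saturated C17 aldehyde (C8 epimers; formyl axial expected to predominate)
Conditions: H2 (1 atm), Pd/C, EtOAc, rt
Reagents that add atoms: none
Why: Heterogeneous hydrogenation of the conjugated C7=C8 bond; hydrogen adds mainly from the face away from C20, which gives the aldehyde with the wrong C8 configuration, corrected in step 18.

Step 18
Reactants: 26 the saturated C17 aldehyde
Product: 28 the (5S,8S,9R,10R) C17 alcohol (C17 equatorial; C11 pivalate), via equatorial aldehyde 27 (not isolated)
Conditions: DBU, CH2Cl2, rt; then NaBH4, MeOH, 0 °C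
Reagents that add atoms: none
Why: Epimerisation through the enolate puts the formyl group equatorial, trans to the equatorial C11 arm and free of the 1,3-diaxial contact with C20, so C8 is set under thermodynamic control; NaBH4 then reduces the aldehyde and leaves the pivalate.

Step 19
Reactants: 28 the C17 alcohol
Product: 29 the C17 tert-butyldimethylsilyl ether (C11 pivalate)
Conditions: t-BuMe2SiCl, imidazole, DMF, rt
Reagents that add atoms: tert-butyldimethylsilyl chloride, CC(C)(C)[Si](C)(C)Cl
Why: Silylation of the primary alcohol; the silyl ether survives hydride, radical and amide-base conditions and falls off with the acetonide at the end.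

Step 20
Reactants: 29 the C17 silyl ether C11 pivalate
Product: 30 the (5S,8S,9R,10R) C11 alcohol (O17 silyl ether, O18/O19 acetonide)
Conditions: i-Bu2AlH, CH2Cl2, −78 °C
Reagents that add atoms: none
Why: Reductive cleavage of the pivalate ester; silyl ether and acetonide are inert to i-Bu2AlH at low temperature.

Step 21
Reactants: 30 the C11 alcohol
Product: 31 the C11 iodide
Conditions: I2, PPh3, imidazole, toluene, rt to 60 °C
Reagents that add atoms: iodine, II
Why: Appel-type iodination: iodide displaces the alkoxyphosphonium group at the primary C11 by SN2; imidazole keeps the medium neutral for the acetonide and the silyl ether.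

Step 22
Reactants: 31 the C11 iodide; 32 3-methylideneoxolan-2-one
Product: 33 the saturated lactone (C11–C12 formed; C13 epimers)
Conditions: (Me3Si)3SiH, AIBN (cat.), 32 (5 equiv), toluene, 80 °C, silane added slowly
Reagents that add atoms: none
Why: Giese reaction: the silyl radical abstracts iodine, the nucleophilic primary C11 radical adds to the terminal carbon of the electron-poor exocyclic alkene of 32, and the lactone-stabilised radical takes hydrogen from the silane; ring B is saturated, so the radical has no alkene to rearrange onto, and the C13 centre is erased in step 23.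

Step 23
Reactants: 33 the saturated lactone
Product: 36 the (5S,8S,9R,10S) protected butenolide (C13=C14), via alpha-phenylselanyl lactone 34 (not isolated), via selenoxide 35 (not isolated)
Conditions: LiN(i-Pr)2, THF, −78 °C; PhSeBr, −78 °C; crude selenide: H2O2, pyridine, CH2Cl2, 0 °C to rt
Reagents that add atoms: none
Why: Selenenylation of the lactone enolate at C13, oxidation to the selenoxide and syn-elimination; elimination into the ring toward C14 gives the endocyclic conjugated butenolide, the usual course for alpha-alkyl gamma-lactones.

Step 24
Reactants: 36 the protected butenolide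
Product: 37 3-{2-[(1R,2S,4aS,8aS)-2,5,5-tris(hydroxymethyl)-8a-methyldecahydronaphthalen-1-yl]ethyl}furan-2(5H)-one (CNP0271381.1)
Conditions: aq. HCl, THF/MeOH, rt
Reagents that add atoms: none
Why: Acid hydrolysis removes the acetonide and the silyl ether in one operation; the butenolide and the four stereocentres, none of which is acid-labile, are untouched.

## Compound list

1 | (S)-(+)-carvone, (5S)-2-methyl-5-(prop-1-en-2-yl)cyclohex-2-en-1-one | C=C(C)[C@H]1CC=C(C)C(=O)C1 | starting material
2 | iodomethane | CI | starting material
3 | lithium dienolate of 1 (O–Li on C1, C1=C6 and C2=C3; not isolated) | C=C(C)[C@H]1CC=C(C)C(O[Li])=C1 | intermediate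
4 | (5S)-2,6-dimethyl-5-(prop-1-en-2-yl)cyclohex-2-en-1-one (C6 epimers) | CC1[C@@H](C(C)=C)CC=C(C)C1=O | intermediate
5 | methyl bromoacetate | COC(=O)CBr | starting material
6 | lithium enolate of 4 (tetrasubstituted C1=C6 enolate; not isolated) | CC1=C(O[Li])C(C)=CC[C@@H]1C(C)=C | intermediate
7 | methyl 2-[(1R,6R)-1,3-dimethyl-2-oxo-6-(prop-1-en-2-yl)cyclohex-3-en-1-yl]acetate | C[C@@]1(CC(=O)OC)[C@@H](C(C)=C)CC=C(C)C1=O | intermediate
8 | 2-[(1R,6R)-2-hydroxy-1,3-dimethyl-6-(prop-1-en-2-yl)cyclohex-3-en-1-yl]ethan-1-ol (carbinol epimers) | C[C@@]1(CCO)[C@@H](C(C)=C)CC=C(C)C1O | intermediate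
9 | 2-[(1R,6R)-1,3-dimethyl-2-oxo-6-(prop-1-en-2-yl)cyclohex-3-en-1-yl]acetaldehyde | C[C@@]1(CC=O)[C@@H](C(C)=C)CC=C(C)C1=O | intermediate
10 | (4aR,7S,8aR)-7-hydroxy-2,8a-dimethyl-5-methylidene-4a,5,6,7,8,8a-hexahydronaphthalen-1(4H)-one | C[C@@]12C[C@@H](O)CC(=C)[C@H]1CC=C(C)C2=O | intermediate
11 | O-[(2S,4aR,8aR)-7,8a-dimethyl-4-methylidene-8-oxo-1,2,3,4,4a,5,8,8a-octahydronaphthalen-2-yl] O-phenyl carbonothioate | C[C@@]12C[C@@H](OC(=S)Oc3ccccc3)CC(=C)[C@H]1CC=C(C)C2=O | intermediate
12 | (4aR,8aR)-2,8a-dimethyl-5-methylidene-4a,5,6,7,8,8a-hexahydronaphthalen-1(4H)-one | C[C@@]12CCCC(=C)[C@H]1CC=C(C)C2=O | intermediate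
13 | (4aR,8aR)-2,8a-dimethyl-5-methylidene-1-[(trimethylsilyl)methyl]-1,4,4a,5,6,7,8,8a-octahydronaphthalen-1-ol (C9 carbinol epimers) | C[C@@]12CCCC(=C)[C@H]1CC=C(C)C2(O)C[Si](C)(C)C | intermediate
14 | C18 organoborane: 13 with C4=C18 converted into C4H–C18H2–(9-borabicyclo[3.3.1]nonan-9-yl) (not isolated) | C[C@@]12CCCC(CB3C4CCCC3CCC4)[C@H]1CC=C(C)C2(O)C[Si](C)(C)C | intermediate
15 | C18 primary alcohol: 13 with C4=C18 converted into C4H–CH2OH (C4 epimers) | C[C@@]12CCCC(CO)[C@H]1CC=C(C)C2(O)C[Si](C)(C)C | intermediate
16 | C18 aldehyde: 15 with CH2OH oxidised to CHO | C[C@@]12CCCC(C=O)[C@H]1CC=C(C)C2(O)C[Si](C)(C)C | intermediate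
17 | aldol adduct: 16 with an added CH2OH (C19) on C4 (not isolated) | C[C@@]12CCCC(CO)(C=O)[C@H]1CC=C(C)C2(O)C[Si](C)(C)C | intermediate
18 | 4,4-bis(hydroxymethyl) triol with the C9 carbinol and C7=C8 | C[C@@]12CCCC(CO)(CO)[C@H]1CC=C(C)C2(O)C[Si](C)(C)C | intermediate
19 | O18,O19-acetonide of 18 (spiro 2,2-dimethyl-1,3-dioxane at C4) | C[C@@]12CCCC3(COC(C)(C)OC3)[C@H]1CC=C(C)C2(O)C[Si](C)(C)C | intermediate
20 | (5S,10R) diene acetonide: exocyclic C9=C11, C7=C8 with C17 methyl | C[C@@]12CCCC3(COC(C)(C)OC3)[C@H]1CC=C(C)C2=C | intermediate
21 | C11 organoborane from 20: C9H–C11H2–(9-borabicyclo[3.3.1]nonan-9-yl), H9 anti to C20 (not isolated) | C[C@@]12CCCC3(COC(C)(C)OC3)[C@H]1CC=C(C)[C@H]2CB4C5CCCC4CCC5 | intermediate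
22 | (5S,9R,10R) C11 alcohol with C7=C8, acetonide at C4 | C[C@@]12CCCC3(COC(C)(C)OC3)[C@H]1CC=C(C)[C@H]2CO | intermediate
23 | C11 pivalate of 22 | C[C@@]12CCCC3(COC(C)(C)OC3)[C@H]1CC=C(C)[C@H]2COC(=O)C(C)(C)C | intermediate
24 | C17 allylic alcohol: 23 with the C8 methyl oxidised to CH2OH (not isolated) | C[C@@]12CCCC3(COC(C)(C)OC3)[C@H]1CC=C(CO)[C@H]2COC(=O)C(C)(C)C | intermediate
25 | C17 enal: 23 with the C8 methyl oxidised to CHO | C[C@@]12CCCC3(COC(C)(C)OC3)[C@H]1CC=C(C=O)[C@H]2COC(=O)C(C)(C)C | intermediate
26 | saturated C17 aldehyde (C8 epimers) | C[C@@]12CCCC3(COC(C)(C)OC3)[C@H]1CCC(C=O)[C@H]2COC(=O)C(C)(C)C | intermediate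
27 | saturated C17 aldehyde with equatorial formyl group (not isolated) | C[C@@]12CCCC3(COC(C)(C)OC3)[C@H]1CC[C@H](C=O)[C@H]2COC(=O)C(C)(C)C | intermediate
28 | (5S,8S,9R,10R) C17 alcohol, C11 pivalate, acetonide at C4 | C[C@@]12CCCC3(COC(C)(C)OC3)[C@H]1CC[C@H](CO)[C@H]2COC(=O)C(C)(C)C | intermediate
29 | O17 tert-butyldimethylsilyl ether of 28 | C[C@@]12CCCC3(COC(C)(C)OC3)[C@H]1CC[C@H](CO[Si](C)(C)C(C)(C)C)[C@H]2COC(=O)C(C)(C)C | intermediate
30 | (5S,8S,9R,10R) C11 alcohol with O17 silyl ether and acetonide at C4 | C[C@@]12CCCC3(COC(C)(C)OC3)[C@H]1CC[C@H](CO[Si](C)(C)C(C)(C)C)[C@H]2CO | intermediate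
31 | C11 iodide from 30 | C[C@@]12CCCC3(COC(C)(C)OC3)[C@H]1CC[C@H](CO[Si](C)(C)C(C)(C)C)[C@H]2CI | intermediate
32 | 3-methylideneoxolan-2-one | C=C1CCOC1=O | starting material
33 | saturated lactone: 3-substituted oxolan-2-one linked through C12–C11 to C9 (C13 epimers) | C[C@@]12CCCC3(COC(C)(C)OC3)[C@H]1CC[C@H](CO[Si](C)(C)C(C)(C)C)[C@H]2CCC1CCOC1=O | intermediate
34 | alpha-phenylselanyl lactone from 33 (not isolated) | C[C@@]12CCCC3(COC(C)(C)OC3)[C@H]1CC[C@H](CO[Si](C)(C)C(C)(C)C)[C@H]2CCC1([Se]c4ccccc4)CCOC1=O | intermediate
35 | selenoxide of 34 (not isolated) | C[C@@]12CCCC3(COC(C)(C)OC3)[C@H]1CC[C@H](CO[Si](C)(C)C(C)(C)C)[C@H]2CCC1([Se](=O)c4ccccc4)CCOC1=O | intermediate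
36 | (5S,8S,9R,10S) protected butenolide: target with O18/O19 acetonide and O17 silyl ether | C[C@@]12CCCC3(COC(C)(C)OC3)[C@H]1CC[C@H](CO[Si](C)(C)C(C)(C)C)[C@H]2CCC1=CCOC1=O | intermediate
37 | 3-{2-[(1R,2S,4aS,8aS)-2,5,5-tris(hydroxymethyl)-8a-methyldecahydronaphthalen-1-yl]ethyl}furan-2(5H)-one | C[C@@]12CCCC(CO)(CO)[C@H]1CC[C@H](CO)[C@H]2CCC1=CCOC1=O | target

## Step count and least certain steps

Total step count: 24. Longest linear sequence: 24 steps from 1 (2, 5 and 32 are bought).

Step 5 (key step). The hydrogen transfer needs the aluminium-bound oxygen axial, where it is syn-axial to the C20 methyl. If this slows the concerted path, the reaction may turn stepwise through the C4 cation, with chloride capture or proton loss toward C3 or C5 in place of C18. Competitive binding of the Lewis acid to the enone may also stall the reaction. The fallback forms the same C2–C3 bond by a polar allylation and sets out from 9. Ene-type chlorination of the isopropenyl group (Ca(OCl)2, CO2, CH2Cl2/H2O, 0 °C; the electron-poor enone alkene does not react) should give the 2-(chloromethyl)allyl keto-aldehyde F1. Intramolecular Nozaki–Hiyama allylation with CrCl2 (divalent chromium) in THF, which adds to aldehydes in preference to ketones, should then close ring A. The allyl unit is symmetrical, so either terminus gives the constitution of 10, and the route is rejoined at 10 as a mixture of C2 epimers that converges in step 7.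

Step 16. The ene step of the SeO2 oxidation may remove the axial C9 hydrogen instead of a C17 hydrogen, which leads to hydroxylation at C9, and the acidic selenium species may loosen the acetonide. The fallback moves the oxidation to a point where C9 carries no hydrogen and sets out from 19.
- SeO2/t-BuOOH should give the C17 allylic alcohol F2, and silylation (t-BuMe2SiCl, imidazole) the silyl ether F3.
- KH should give the diene F4.
- 9-BBN followed by NaOH/H2O2 should give, through the organoborane F5, the homoallylic alcohol F6.
- Hydrogenation with [Ir(cod)(PCy3)(py)]PF6, directed by the C11 hydroxyl to the face syn to C20, should deliver 30, where the route is rejoined.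

This detour is three steps shorter. It is held in reserve because it replaces thermodynamic control at C8 by a directed hydrogenation against the steric bias of C20, and because it exposes the acid-sensitive carbinol to the oxidant.

Step 11. The aldol at the hindered C4, next to the ring fusion, may be slow or reversible, and the hydride transfer of the Cannizzaro stage may stop short. The fallback separates bond formation from reduction and sets out from 16: aldol with aqueous formaldehyde under mild base (K2CO3, THF/H2O), isolation of 17, and reduction with NaBH4 in MeOH, rejoining at 18. No new compound is involved.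

Step 22. The C11 radical may be reduced before it adds, the acceptor may oligomerise, or a 1,5-hydrogen shift may move the radical into the ring. The fallback changes the bond that is formed (C12–C13 in place of C11–C12) and sets out from 30.
- Dess–Martin oxidation should give the C11 aldehyde F7, whose C9 centre is already in its more stable equatorial form.
- Wittig methylenation (Ph3P=CH2, THF) should give the C9 vinyl compound F8.
- 9-BBN should give the C12 organoborane F9.
- B-alkyl Suzuki–Miyaura coupling with bought 3-bromofuran-2(5H)-one (Pd(dppf)Cl2, AsPh3, Cs2CO3, DMF/THF/H2O) should give 36 directly, where the route is rejoined.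

The double bond is then placed by construction, and steps 21 to 23 are bypassed.

Step 23. The selenoxide may eliminate toward C12 and give the exocyclic alkylidene lactone, and excess oxidant may attack the butenolide. The fallback sets out from 33 with step 23 run as described: the exocyclic isomer F10 is not discarded but heated with RhCl3·3H2O (cat.) in ethanol, which should move the double bond into the ring to the more stable endocyclic butenolide. These acidic conditions are expected to remove the acetonide and the silyl ether as well, so this detour rejoins the route at 37. If the protecting groups survive, step 24 follows.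

## Further compounds

F1 | step 5 | 2-[(1R,6S)-6-(3-chloroprop-1-en-2-yl)-1,3-dimethyl-2-oxocyclohex-3-en-1-yl]acetaldehyde | C[C@@]1(CC=O)[C@@H](C(CCl)=C)CC=C(C)C1=O
F2 | step 16 | C17 allylic alcohol of 19 (C8 methyl oxidised to CH2OH, C9 carbinol retained) | C[C@@]12CCCC3(COC(C)(C)OC3)[C@H]1CC=C(CO)C2(O)C[Si](C)(C)C
F3 | step 16 | O17 tert-butyldimethylsilyl ether of F2 | C[C@@]12CCCC3(COC(C)(C)OC3)[C@H]1CC=C(CO[Si](C)(C)C(C)(C)C)C2(O)C[Si](C)(C)C
F4 | step 16 | diene acetonide with exocyclic C9=C11, C7=C8 and C17 silyl ether | C[C@@]12CCCC3(COC(C)(C)OC3)[C@H]1CC=C(CO[Si](C)(C)C(C)(C)C)C2=C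
F5 | step 16 | C11 organoborane from F4 (9-borabicyclo[3.3.1]nonan-9-yl on C11, H9 anti to C20) | C[C@@]12CCCC3(COC(C)(C)OC3)[C@H]1CC=C(CO[Si](C)(C)C(C)(C)C)[C@H]2CB4C5CCCC4CCC5
F6 | step 16 | C11 alcohol with C7=C8 and C17 silyl ether | C[C@@]12CCCC3(COC(C)(C)OC3)[C@H]1CC=C(CO[Si](C)(C)C(C)(C)C)[C@H]2CO
F0 | step 11 | none | none
F7 | step 22 | C11 aldehyde from 30 | C[C@@]12CCCC3(COC(C)(C)OC3)[C@H]1CC[C@H](CO[Si](C)(C)C(C)(C)C)[C@H]2C=O
F8 | step 22 | C9 vinyl compound (C11=C12) | C[C@@]12CCCC3(COC(C)(C)OC3)[C@H]1CC[C@H](CO[Si](C)(C)C(C)(C)C)[C@H]2C=C
F9 | step 22 | C12 organoborane from F8 (9-borabicyclo[3.3.1]nonan-9-yl on C12) | C[C@@]12CCCC3(COC(C)(C)OC3)[C@H]1CC[C@H](CO[Si](C)(C)C(C)(C)C)[C@H]2CCB4C5CCCC4CCC5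
F10 | step 23 | exocyclic C12=C13 alkylidene lactone isomer of 36 (alkene geometry undefined) | C[C@@]12CCCC3(COC(C)(C)OC3)[C@H]1CC[C@H](CO[Si](C)(C)C(C)(C)C)[C@H]2CC=C1CCOC1=O
A1 | alternative 1 | trans-fused C6=C7 octalin with C11 aldehyde, axial C17 silyloxymethyl arm and 4,4-bis(benzyloxymethyl) group | C[C@@]12CCCC(COCc3ccccc3)(COCc3ccccc3)[C@H]1C=C[C@@H](CO[Si](C)(C)C(C)(C)C)[C@H]2C=O
A2 | alternative 2 | C5=C6 octalin acid with quaternary C10, equatorial C17 benzyloxymethyl arm, axial C9 carboxylic acid and C4 acetonide | C[C@@]12CCCC3(COC(C)(C)OC3)C1=CC[C@H](COCc1ccccc1)[C@@H]2C(=O)O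
A3 | alternative 3 | ent-drimane-11,17-diol with the C4 acetonide | C[C@@]12CCCC3(COC(C)(C)OC3)[C@H]1CC[C@H](CO)[C@H]2CO
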